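## The problem

Compound 17 is a cyclised diarylheptanoid. Its chain is numbered here from the guaiacyl ring (ring A) to the p-hydroxyphenyl ring (ring B): C1 is the ring CH bearing ring A, C3 the ketone, C5 the ring CH bearing the side chain, C6 the carbinol and C7 the benzylic CH2 of ring B; an ether oxygen joins C1 and C5 into a tetrahydropyran-4-one. Read from the structure, the stereocentres are 1S, 5R and 6S, that is (2S,6R,1'S) in ring nomenclature. This means a 2,6-cis ring with both substituents equatorial and an erythro (anti) relation between the oxygens on C5 and C6. C6 maps onto the α-carbon of L-tyrosine and can be bought; it can direct C5 by 1,2-induction in an addition to a C5 aldehyde, and C5 can direct C1 across the ring oxygen through a chair-like closure, so one purchased centre can in principle set the other two. The fragile features are these: both ring C–O bonds are β to the C3 carbonyl, so base can open the ring by β-elimination on either side; the C1–O bond is also a p-hydroxybenzylic ether that ionises in strong acid and is at risk under hydrogenolysis; and a free guaiacol is oxidised by periodate or ozone. The feature that makes the key step possible is the local symmetry about C3. The carbonyl is flanked by two methylenes, C2 and C4, each attached to an oxygen-bearing carbon, so C2–C3–C4 corresponds to a 2-substituted allyl unit that is nucleophilic at both ends and carries an exocyclic methylene in place of the ketone oxygen. C1 is at the aldehyde oxidation level and corresponds to vanillin.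

## Retrosynthesis

**17 to 16 (three O–Si bonds).** Both phenols and the C6 hydroxyl are carried as tert-butyldimethylsilyl ethers in 16. One kind of protecting group allows one final operation. Benzyl ethers would need hydrogenolysis beside the benzylic C1–O bond, and esters would need base at a β-alkoxy ketone. The skeleton of 16 is no simpler, but it tolerates the Lewis acids and oxidant used earlier. The forward step must be neither basic nor strongly acidic.

**16 to 14 (C3=O from C3=CH2).** The ketone is traced to the exocyclic methylene of 14. A free ketone would be a β-alkoxy ketone exposed to every Lewis-acid step, and a thioketal would need oxidative or soft-metal removal beside two electron-rich rings. The alkene is inert, is unveiled in one step, and is exactly what an allylsilane leaves behind after ring closure. The forward reaction must cleave a 1,1-disubstituted alkene without touching aryl silyl ethers.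

**14 to 10 and 12 (O–C1 and C1–C2).** Cutting these two bonds opens the ring to hydroxy allylsilane 10 and aldehyde 12.
- The mirror cut (O–C5 and C4–C5) would place the electron-rich benzylic carbinol in the allylsilane partner, where it ionises easily, and would make the α-silyloxy aldehyde 7 the cationic partner, where the neighbouring oxygen destabilises the oxocarbenium ion.
- A plain Prins cyclisation of a homoallylic alcohol would give a C3 halide or alcohol that needs extra oxidation, and is prone to oxonia-Cope scrambling with electron-rich aryl aldehydes.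
- The chosen cut puts the cation at C1, where ring A stabilises it, and forms two bonds, the ring and the C1 stereocentre together. It removes the ring, one stereocentre and ring A from the problem.
- The forward reaction must give the 2,6-cis isomer and must be trapped by the allylsilane faster than any cation rearrangement.

**10 to 7 and 9 (C4–C5).** This cut gives aldehyde 7 and the bifunctional allyl reagent 9, a stannane at one end and a silane at the other. The erythro relation requires non-chelated Felkin–Anh addition, which is why the C6 oxygen carries a bulky silyl group and why a monodentate boron Lewis acid is used. Building the allylsilane from an ester after an aldol step is longer and is kept as a fallback. The forward reaction must engage only the tin terminus.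

**9 to 8 (C–Sn).** The stannane comes from the commercial allylic chloride 8 and a stannyl anion in one step.

**7 to 6, 5, 4 and 1 (C6–O from C6–N; oxidation-level changes).** C6, C7 and ring B come intact from L-tyrosine 1. The amino group is replaced by hydroxyl with retention (4), the acid is esterified (5), both hydroxyls are silylated (6) and the ester is reduced to the aldehyde (7). Asymmetric dihydroxylation of a cinnamate or opening of a glycidyl ether would build what tyrosine already contains. The forward sequence must keep the α-centre intact, which matters most at the aldehyde stage.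

**12 to 11 (O–Si).** Vanillin 11 is silylated so that the phenol does not interfere in the annulation and shares its final deprotection with the other silyl ethers.

## Roads not taken

**Alternative 1: silyl dithiane linchpin.**
- Cut: C2–C3 and C3–C4, with C3 as the carbon of silyl dithiane A4.
- Forward key step: lithiated A4 would open the C4 terminus of epoxide A2, which carries C5, C6 and ring B. HMPA would trigger 1,4-Brook migration of silicon to the new C5 alkoxide, and the regenerated dithiane anion would open aryl oxirane A3 at C2 to give A1 in one flask.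
- Merits: three-component convergence; C3 at the ketone oxidation level from the start; the C5/C6 relation is fixed in A2 beforehand. In that last respect it is more secure than the chosen plan, whose C5 depends on a Felkin–Anh preference.
- Weak points for 17:
  - The key step closes no ring and leaves C1 as an uncontrolled carbinol. Ring closure then needs oxidation at C1, desilylation at C5 and reductive etherification of the hemiketal.
  - The dithiane must be hydrolysed with oxidants or soft metal salts beside two electron-rich rings, and three benzyl ethers must be hydrogenolysed next to the benzylic C1–O bond.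
  - A3 is an electron-rich styrene oxide, prone to Meinwald rearrangement with lithium salts and to attack at the benzylic carbon.
  - A2 itself needs several steps.
- Comparison: against the better-secured C5, the chosen plan forms the ring and controls C1 in one operation, needs two steps from the key step to 17 instead of about five, and has no thioketal or benzyl ether to remove.

**Alternative 2: stereospecific epoxide opening.**
- Cut: the ring C5–O bond.
- Forward key step: hydroxy epoxide A6, with the (S)-C1 carbinol, a C3 dithiane and a trans-(5S,6S)-epoxide, would cyclise by 6-exo attack of the C1 hydroxyl on C5 with inversion. This closes the pyran and releases the C6 hydroxyl of A5.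
- Merits: the closure is stereospecific; C5 and C6 both come from one reagent-controlled epoxidation of an (E)-alkene; the gem-disubstituted C3 favours cyclisation; the C6 hydroxyl appears unprotected. For C5/C6 this is better stereocontrol than a Felkin–Anh addition.
- Weak points for 17:
  - C1 must be set by a separate asymmetric operation, and any C1 epimer is carried into a 2,6-trans pyran that cannot be corrected.
  - The isolated (E)-alkene is neither an allylic alcohol nor conjugated, so only dioxirane-type (Shi) epoxidation applies, and this is incompatible with the oxidisable dithiane sulfur unless the order of events is rearranged.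
  - The closure needs acid at a p-alkoxybenzylic alcohol, which can ionise or dehydrate.
  - Dithiane removal and benzyl hydrogenolysis remain at the end.
- Comparison: the chosen plan uses one purchased stereocentre, obtains C1 from the chair without a reagent, and is shorter. It concedes the tighter control at C5.

**Alternative 3: Petasis–Ferrier rearrangement.**
- Cut: C4–C5 within the ring.
- Forward key step: enol acetal A8, from β-hydroxy acid A9 and aldehyde 7 by acetalisation and carbonyl methylenation with Cp2TiMe2, would be opened by Me2AlCl between C5 and the enol oxygen. The aluminium enolate would then add to the C5 oxocarbenium ion to give A7, which is identical with 16.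
- Merits: the ketone is delivered directly, which saves the oxidative cleavage; C5 is set by the chair relative to C1 and does not depend on Felkin–Anh selectivity; the protecting groups and final step are the same. After the key step this road is one step shorter.
- Weak points for 17:
  - A9 needs an asymmetric acetate aldol or an asymmetric β-keto ester reduction, which adds a second source of chirality and several steps.
  - Acetalisation uses the epimerisable aldehyde 7 under Lewis acid, and the methylenation needs heat and stoichiometric titanium.
  - The rearrangement needs a strong Lewis acid on a substrate whose C1–O bond is a p-silyloxybenzylic ether. Ionisation there, not at C5–O, would erase C1, the centre meant to relay chirality. The wanted C5 cation is disfavoured by the adjacent C6 silyloxy group.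
- Comparison: the chosen plan places the cation at C1, where the electron-rich ring helps, and creates C1 without putting it at risk. It pays one extra step for unveiling the ketone, and its overall step count is similar or lower.

Key step: step 8

## Route

Assumption: L-tyrosine, vanillin, 2-(chloromethyl)-3-(trimethylsilyl)prop-1-ene and the common reagents are purchased. TBS = tert-butyldimethylsilyl, TMS = trimethylsilyl.

Step 1
Reactants: 1 L-tyrosine
Product: 4 (S)-2-hydroxy-3-(4-hydroxyphenyl)propanoic acid, via diazonium carboxylate 2 (not isolated), via α-lactone 3 (not isolated)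
Conditions: NaNO2, 1 M aq. H2SO4, 0 °C to rt
Reagents that add atoms: water, O
Why: Diazotisation of the α-amino acid with nitrous acid; the carboxylate displaces N2 from 2 with inversion to give α-lactone 3, and water opens 3 with a second inversion, so the future C6 keeps the S configuration. The reaction is long established for α-amino acids including tyrosine, and cold dilute acid limits C-nitrosation of the phenol.

Step 2
Reactants: 4 (S)-2-hydroxy-3-(4-hydroxyphenyl)propanoic acid
Product: 5 methyl (S)-2-hydroxy-3-(4-hydroxyphenyl)propanoate
Conditions: MeOH, H2SO4 (cat.), reflux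
Reagents that add atoms: methanol, CO
Why: Fischer esterification; the stereocentre is not involved and the phenol does not react.

Step 3
Reactants: 5 methyl (S)-2-hydroxy-3-(4-hydroxyphenyl)propanoate
Product: 6 methyl (S)-2-(TBS-oxy)-3-[4-(TBS-oxy)phenyl]propanoate
Conditions: TBSCl (2.5 equiv), imidazole, DMF, rt
Reagents that add atoms: tert-butyldimethylsilyl chloride, CC(C)(C)[Si](C)(C)Cl
Why: Standard silylation of a phenol and a secondary α-hydroxy ester; the bulky, weakly coordinating silyl ether on the C6 oxygen is what later enforces non-chelated addition.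

Step 4
Reactants: 6 methyl (S)-2-(TBS-oxy)-3-[4-(TBS-oxy)phenyl]propanoate
Product: 7 (S)-2-(TBS-oxy)-3-[4-(TBS-oxy)phenyl]propanal
Conditions: iBu2AlH (1.1 equiv), CH2Cl2, −78 °C; aq. KNaC4H4O6 (tartrate) work-up
Reagents that add atoms: none
Why: Partial reduction of the ester; the tetrahedral aluminium hemiacetal is stable at −78 °C and releases the aldehyde only on work-up, a standard operation for α-silyloxy esters. Aldehyde 7 is used at once without chromatography to avoid α-epimerisation.

Step 5
Reactants: 8 2-(chloromethyl)-3-(trimethylsilyl)prop-1-ene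
Product: 9 tributyl{2-[(trimethylsilyl)methyl]prop-2-en-1-yl}stannane
Conditions: Bu3SnH, LiN(iPr)2, THF, 0 °C; then 8, −78 °C to rt
Reagents that add atoms: tributyltin hydride (converted in the flask into Bu3SnLi), CCCC[SnH](CCCC)CCCC
Why: Nucleophilic substitution of the allylic chloride by Bu3SnLi; direct and allylic (SN2') displacement give the same constitution, and the C–Si bond is untouched.

Step 6
Reactants: 7 (S)-2-(TBS-oxy)-3-[4-(TBS-oxy)phenyl]propanal; 9 tributyl{2-[(trimethylsilyl)methyl]prop-2-en-1-yl}stannane
Product: 10 (2S,3R)-2-(TBS-oxy)-1-[4-(TBS-oxy)phenyl]-5-[(trimethylsilyl)methyl]hex-5-en-3-ol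
Conditions: BF3·OEt2 (1.1 equiv), CH2Cl2, −78 °C; sat. aq. NaHCO3 added at −78 °C
Reagents that add atoms: none
Why: Lewis-acid-promoted allylstannane addition through an open transition state (the tin counterpart of the Hosomi–Sakurai allylation); BF3 is monodentate and the silyl ether a poor donor, so no chelate forms and attack occurs anti to the C6–O bond (polar Felkin–Anh model), which sets C5 as R, erythro to C6. The stannane terminus is far more nucleophilic than the silane terminus, so the C–Si bond should survive at −78 °C, and the cold basic quench prevents protodesilylation.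

Step 7
Reactants: 11 vanillin
Product: 12 4-(TBS-oxy)-3-methoxybenzaldehyde
Conditions: TBSCl, imidazole, DMF, rt
Reagents that add atoms: tert-butyldimethylsilyl chloride, CC(C)(C)[Si](C)(C)Cl
Why: Routine phenol silylation; the aldehyde is unaffected.

Step 8
Reactants: 10 (2S,3R)-2-(TBS-oxy)-1-[4-(TBS-oxy)phenyl]-5-[(trimethylsilyl)methyl]hex-5-en-3-ol; 12 4-(TBS-oxy)-3-methoxybenzaldehyde
Product: 14 (2S,6R)-2-[4-(TBS-oxy)-3-methoxyphenyl]-6-{(1S)-1-(TBS-oxy)-2-[4-(TBS-oxy)phenyl]ethyl}-4-methylenetetrahydro-2H-pyran (2,6-cis), via oxocarbenium triflate 13 (not isolated)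
Conditions: TMSOTf (1.1 equiv), Et2O, −78 °C; sat. aq. NaHCO3
Reagents that add atoms: none
Why: TMSOTf joins the C5 hydroxyl of 10 and the carbonyl of 12 (silylation, hemiacetal formation, ionisation) into the aryl-conjugated (E)-oxocarbenium ion 13; the alkene terminus of the tethered allylsilane (C2) attacks C1, and loss of the trimethylsilyl group from the developing β-silyl cation leaves the exocyclic methylene on C3. The closest known reaction type is the TMSOTf-promoted annulation of hydroxy allylsilanes with aldehydes (intramolecular Hosomi–Sakurai or silyl-Prins cyclisation), which gives 2,6-cis-4-methylenetetrahydropyrans. The one ring formed, the tetrahydropyran, closes in a 6-endo-trig mode through a chair transition state in which the C5 side chain and the C1 aryl group of the (E)-ion are both equatorial. The new stereocentre C1 is therefore set as S by the existing C5 centre through the chair, giving the 2,6-cis ring, while C5 and C6 are not touched. The step needs oxocarbenium formation to beat protodesilylation and ring closure to outrun oxonia-Cope exchange, to which electron-rich aryl oxocarbenium ions are prone; the high nucleophilicity of the allylsilane and the irreversible loss of silicon should make closure fast, and ether at −78 °C tempers the triflic acid formed. The 2,6-cis ether is also the thermodynamically preferred isomer, so any reversible ionisation of the benzylic C1–O bond would lead back to it.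

Step 9
Reactants: 14 (2S,6R)-2-[4-(TBS-oxy)-3-methoxyphenyl]-6-{(1S)-1-(TBS-oxy)-2-[4-(TBS-oxy)phenyl]ethyl}-4-methylenetetrahydro-2H-pyran
Product: 16 (2S,6R)-2-[4-(TBS-oxy)-3-methoxyphenyl]-6-{(1S)-1-(TBS-oxy)-2-[4-(TBS-oxy)phenyl]ethyl}tetrahydro-4H-pyran-4-one, via diol 15 (not isolated)
Conditions: OsO4 (2 mol %), NaIO4 (4 equiv), 2,6-lutidine, 1,4-dioxane/H2O 3:1, rt
Reagents that add atoms: osmium tetroxide (catalytic, delivers the oxygen), O=[Os](=O)(=O)=O; sodium periodate (terminal oxidant that resupplies it), [Na+].[O-]I(=O)(=O)=O
Why: Lemieux–Johnson oxidation: OsO4 dihydroxylates the unhindered 1,1-disubstituted alkene to diol 15, which NaIO4 cleaves to the ketone and formaldehyde while reoxidising osmium. 2,6-Lutidine keeps the medium near neutral, which suppresses α-hydroxylation and spares the silyl ethers and the β-alkoxy ketone; the silylated phenols are inert to periodate and no stereocentre is affected.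

Step 10
Reactants: 16 (2S,6R)-2-[4-(TBS-oxy)-3-methoxyphenyl]-6-{(1S)-1-(TBS-oxy)-2-[4-(TBS-oxy)phenyl]ethyl}tetrahydro-4H-pyran-4-one
Product: 17 (2S,6R)-2-(4-hydroxy-3-methoxyphenyl)-6-[(1S)-1-hydroxy-2-(4-hydroxyphenyl)ethyl]tetrahydro-4H-pyran-4-one (CNP0222055.1)
Conditions: HF·pyridine, pyridine/THF, 0 °C to rt
Reagents that add atoms: none
Why: Fluoride-assisted cleavage of all three Si–O bonds by pyridine-buffered HF; the medium is not basic, so the β-alkoxy ketone should not open by β-elimination, and not strongly acidic, so the benzylic C1–O bond should not ionise. No stereocentre is formed or touched.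

## Compound list

1 | L-tyrosine | N[C@@H](Cc1ccc(O)cc1)C(=O)O | starting material
2 | (S)-1-carboxylato-2-(4-hydroxyphenyl)ethanediazonium (diazonium carboxylate) | N#[N+][C@@H](Cc1ccc(O)cc1)C(=O)[O-] | intermediate
3 | (R)-3-(4-hydroxybenzyl)oxiran-2-one (α-lactone) | O=C1O[C@@H]1Cc1ccc(O)cc1 | intermediate
4 | (S)-2-hydroxy-3-(4-hydroxyphenyl)propanoic acid | O[C@@H](Cc1ccc(O)cc1)C(=O)O | intermediate
5 | methyl (S)-2-hydroxy-3-(4-hydroxyphenyl)propanoate | COC(=O)[C@@H](O)Cc1ccc(O)cc1 | intermediate
6 | methyl (S)-2-(tert-butyldimethylsilyloxy)-3-[4-(tert-butyldimethylsilyloxy)phenyl]propanoate | COC(=O)[C@@H](O[Si](C)(C)C(C)(C)C)Cc1ccc(O[Si](C)(C)C(C)(C)C)cc1 | intermediate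
7 | (S)-2-(tert-butyldimethylsilyloxy)-3-[4-(tert-butyldimethylsilyloxy)phenyl]propanal | O=C[C@@H](O[Si](C)(C)C(C)(C)C)Cc1ccc(O[Si](C)(C)C(C)(C)C)cc1 | intermediate
8 | 2-(chloromethyl)-3-(trimethylsilyl)prop-1-ene | ClCC(=C)C[Si](C)(C)C | starting material
9 | tributyl{2-[(trimethylsilyl)methyl]prop-2-en-1-yl}stannane | CCCC[Sn](CCCC)(CCCC)CC(=C)C[Si](C)(C)C | intermediate
10 | (2S,3R)-2-(tert-butyldimethylsilyloxy)-1-[4-(tert-butyldimethylsilyloxy)phenyl]-5-[(trimethylsilyl)methyl]hex-5-en-3-ol | C[Si](C)(C)CC(=C)C[C@@H](O)[C@@H](O[Si](C)(C)C(C)(C)C)Cc1ccc(O[Si](C)(C)C(C)(C)C)cc1 | intermediate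
11 | vanillin (4-hydroxy-3-methoxybenzaldehyde) | COc1cc(C=O)ccc1O | starting material
12 | 4-(tert-butyldimethylsilyloxy)-3-methoxybenzaldehyde | COc1cc(C=O)ccc1O[Si](C)(C)C(C)(C)C | intermediate
13 | (E)-[4-(tert-butyldimethylsilyloxy)-3-methoxybenzylidene]{(2S,3R)-2-(tert-butyldimethylsilyloxy)-1-[4-(tert-butyldimethylsilyloxy)phenyl]-5-[(trimethylsilyl)methyl]hex-5-en-3-yl}oxonium triflate | COc1cc(/C=[O+]/[C@H](CC(=C)C[Si](C)(C)C)[C@@H](O[Si](C)(C)C(C)(C)C)Cc2ccc(O[Si](C)(C)C(C)(C)C)cc2)ccc1O[Si](C)(C)C(C)(C)C.[O-]S(=O)(=O)C(F)(F)F | intermediate
14 | (2S,6R)-2-[4-(tert-butyldimethylsilyloxy)-3-methoxyphenyl]-6-{(1S)-1-(tert-butyldimethylsilyloxy)-2-[4-(tert-butyldimethylsilyloxy)phenyl]ethyl}-4-methylenetetrahydro-2H-pyran | COc1cc([C@@H]2CC(=C)C[C@H]([C@@H](O[Si](C)(C)C(C)(C)C)Cc3ccc(O[Si](C)(C)C(C)(C)C)cc3)O2)ccc1O[Si](C)(C)C(C)(C)C | intermediate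
15 | (2S,6R)-2-[4-(tert-butyldimethylsilyloxy)-3-methoxyphenyl]-6-{(1S)-1-(tert-butyldimethylsilyloxy)-2-[4-(tert-butyldimethylsilyloxy)phenyl]ethyl}-4-(hydroxymethyl)tetrahydro-2H-pyran-4-ol (either C4 epimer) | COc1cc([C@@H]2CC(O)(CO)C[C@H]([C@@H](O[Si](C)(C)C(C)(C)C)Cc3ccc(O[Si](C)(C)C(C)(C)C)cc3)O2)ccc1O[Si](C)(C)C(C)(C)C | intermediate
16 | (2S,6R)-2-[4-(tert-butyldimethylsilyloxy)-3-methoxyphenyl]-6-{(1S)-1-(tert-butyldimethylsilyloxy)-2-[4-(tert-butyldimethylsilyloxy)phenyl]ethyl}tetrahydro-4H-pyran-4-one | COc1cc([C@@H]2CC(=O)C[C@H]([C@@H](O[Si](C)(C)C(C)(C)C)Cc3ccc(O[Si](C)(C)C(C)(C)C)cc3)O2)ccc1O[Si](C)(C)C(C)(C)C | intermediate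
17 | (2S,6R)-2-(4-hydroxy-3-methoxyphenyl)-6-[(1S)-1-hydroxy-2-(4-hydroxyphenyl)ethyl]tetrahydro-4H-pyran-4-one | COc1cc([C@@H]2CC(=O)C[C@H]([C@@H](O)Cc3ccc(O)cc3)O2)ccc1O | target

## Step count and risk

Total: 10 steps. Longest linear sequence: 8 steps (steps 1, 2, 3, 4, 6, 8, 9, 10); steps 5 and 7 are one-step side branches.

**Step 8 (key step).**
- What may go wrong: condensation of the hindered C5 hydroxyl, which sits next to the silyloxy-bearing C6, with the electron-rich and weakly electrophilic aldehyde may be slow. Protodesilylation of the allylsilane by triflic acid or formation of a symmetrical acetal could then compete, and the aryl silyl ether could be partly lost under the Lewis acid.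
- Fallback: generate the same cation from a pre-formed C5–O–C1 linkage instead of by condensation. It sets out from 10, with 12 as the source of the acyl partner.
  - 12 is oxidised (NaClO2, NaH2PO4, 2-methyl-2-butene, tBuOH/H2O) to 4-(tert-butyldimethylsilyloxy)-3-methoxybenzoic acid F1.
  - F1 acylates 10 (DCC, DMAP, CH2Cl2) to give the (2S,3R)-hexenyl 4-(tert-butyldimethylsilyloxy)-3-methoxybenzoate F2.
  - Reductive acetylation (iBu2AlH, CH2Cl2, −78 °C; then Ac2O, pyridine, DMAP) gives the α-acetoxy ether F3.
  - TMSOTf (or SnBr4) in CH2Cl2 at −78 °C ionises F3 to the cation of 13 without releasing water or silanol, and this cyclises as before.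
  - The sequence returns to the route at 14.

**Step 6.**
- What may go wrong: facial selectivity may be insufficient with a small, reactive allyl nucleophile. The product allylsilane may react with a second molecule of BF3-activated aldehyde (premature pyran formation) or be protodesilylated during work-up.
- Fallback: form the C4–C5 bond with an ester enolate equivalent and build the allylsilane afterwards. It sets out from 7.
  - Mukaiyama aldol addition of 1-ethoxy-1-(tert-butyldimethylsilyloxy)ethene (BF3·OEt2, CH2Cl2, −78 °C) follows the same Felkin–Anh model with a bulkier nucleophile and should give ethyl (3R,4S)-4-(tert-butyldimethylsilyloxy)-3-hydroxy-5-[4-(tert-butyldimethylsilyloxy)phenyl]pentanoate F4. The diastereomers could be separated at this stage.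
  - Double addition of TMSCH2MgCl in the presence of CeCl3 (THF, −78 °C to rt) gives the bis(trimethylsilylmethyl) carbinol F5.
  - Peterson elimination of F5 on silica gel returns to the route at 10.

**Step 10.**
- What may go wrong: cleavage of the hindered C6 silyl ether may be slow. Long exposure of the β-alkoxy ketone and the freed p-hydroxybenzylic ether to HF could then cause ring opening and loss of material.
- Fallback: remove the silyl groups before the ketone exists. It sets out from 14.
  - Bu4NF (THF, rt) removes all three silyl groups at the methylene stage, where neither basicity nor long reaction time does harm, giving 4-[(2S,6R)-6-[(1S)-1-hydroxy-2-(4-hydroxyphenyl)ethyl]-4-methylenetetrahydro-2H-pyran-2-yl]-2-methoxyphenol F6.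
  - Ozonolysis (O3, CH2Cl2/MeOH, −78 °C, stopped at the first excess of ozone shown by a dye indicator; then Me2S) cleaves the 1,1-disubstituted alkene, which reacts with ozone much faster than an un-ionised phenol does.
  - The route is rejoined at 17. Periodate is avoided here because it would oxidise the free guaiacol.

**Step 4.**
- What may go wrong: over-reduction to the primary alcohol, incomplete conversion, or epimerisation of the α-silyloxy aldehyde during the aluminium work-up.
- Fallback: a two-step redox sequence. It sets out from 6.
  - Complete reduction (iBu2AlH, 2.5 equiv, CH2Cl2, −78 to 0 °C) gives (S)-2-(tert-butyldimethylsilyloxy)-3-[4-(tert-butyldimethylsilyloxy)phenyl]propan-1-ol F7.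
  - Parikh–Doering oxidation of F7 (SO3·pyridine, DMSO, iPr2NEt, 0 °C) returns to the route at 7.

## Further compounds

F1 | step 8 | 4-(tert-butyldimethylsilyloxy)-3-methoxybenzoic acid | COc1cc(C(=O)O)ccc1O[Si](C)(C)C(C)(C)C
F2 | step 8 | (2S,3R)-2-(tert-butyldimethylsilyloxy)-1-[4-(tert-butyldimethylsilyloxy)phenyl]-5-[(trimethylsilyl)methyl]hex-5-en-3-yl 4-(tert-butyldimethylsilyloxy)-3-methoxybenzoate | COc1cc(C(=O)O[C@H](CC(=C)C[Si](C)(C)C)[C@@H](O[Si](C)(C)C(C)(C)C)Cc2ccc(O[Si](C)(C)C(C)(C)C)cc2)ccc1O[Si](C)(C)C(C)(C)C
F3 | step 8 | [4-(tert-butyldimethylsilyloxy)-3-methoxyphenyl]{[(2S,3R)-2-(tert-butyldimethylsilyloxy)-1-[4-(tert-butyldimethylsilyloxy)phenyl]-5-[(trimethylsilyl)methyl]hex-5-en-3-yl]oxy}methyl acetate (both acetal epimers) | COc1cc(C(OC(C)=O)O[C@H](CC(=C)C[Si](C)(C)C)[C@@H](O[Si](C)(C)C(C)(C)C)Cc2ccc(O[Si](C)(C)C(C)(C)C)cc2)ccc1O[Si](C)(C)C(C)(C)C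
F4 | step 6 | ethyl (3R,4S)-4-(tert-butyldimethylsilyloxy)-3-hydroxy-5-[4-(tert-butyldimethylsilyloxy)phenyl]pentanoate | CCOC(=O)C[C@@H](O)[C@@H](O[Si](C)(C)C(C)(C)C)Cc1ccc(O[Si](C)(C)C(C)(C)C)cc1
F5 | step 6 | (4R,5S)-5-(tert-butyldimethylsilyloxy)-6-[4-(tert-butyldimethylsilyloxy)phenyl]-1-(trimethylsilyl)-2-[(trimethylsilyl)methyl]hexane-2,4-diol | C[Si](C)(C)CC(O)(C[Si](C)(C)C)C[C@@H](O)[C@@H](O[Si](C)(C)C(C)(C)C)Cc1ccc(O[Si](C)(C)C(C)(C)C)cc1
F6 | step 10 | 4-[(2S,6R)-6-[(1S)-1-hydroxy-2-(4-hydroxyphenyl)ethyl]-4-methylenetetrahydro-2H-pyran-2-yl]-2-methoxyphenol | COc1cc([C@@H]2CC(=C)C[C@H]([C@@H](O)Cc3ccc(O)cc3)O2)ccc1O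
F7 | step 4 | (S)-2-(tert-butyldimethylsilyloxy)-3-[4-(tert-butyldimethylsilyloxy)phenyl]propan-1-ol | OC[C@@H](O[Si](C)(C)C(C)(C)C)Cc1ccc(O[Si](C)(C)C(C)(C)C)cc1
A1 | alternative 1 | 1-[4-(benzyloxy)-3-methoxyphenyl]-2-{2-[(2R,3S)-3-(benzyloxy)-4-[4-(benzyloxy)phenyl]-2-(tert-butyldimethylsilyloxy)butyl]-1,3-dithian-2-yl}ethanol (both C1 epimers) | COc1cc(C(O)CC2(C[C@@H](O[Si](C)(C)C(C)(C)C)[C@@H](OCc3ccccc3)Cc3ccc(OCc4ccccc4)cc3)SCCCS2)ccc1OCc1ccccc1
A2 | alternative 1 | (R)-2-{(S)-1-(benzyloxy)-2-[4-(benzyloxy)phenyl]ethyl}oxirane | C1O[C@H]1[C@@H](OCc1ccccc1)Cc1ccc(OCc2ccccc2)cc1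
A3 | alternative 1 | 2-[4-(benzyloxy)-3-methoxyphenyl]oxirane (racemic) | COc1cc(C2CO2)ccc1OCc1ccccc1
A4 | alternative 1 | 2-(tert-butyldimethylsilyl)-1,3-dithiane | CC(C)(C)[Si](C)(C)C1SCCCS1
A5 | alternative 2 | C3 1,3-dithiane of 17 with both phenols as benzyl ethers, (1S,5R,6S) | COc1cc([C@@H]2CC3(C[C@H]([C@@H](O)Cc4ccc(OCc5ccccc5)cc4)O2)SCCCS3)ccc1OCc1ccccc1
A6 | alternative 2 | (S)-1-[4-(benzyloxy)-3-methoxyphenyl]-2-[2-({(2S,3S)-3-[4-(benzyloxy)benzyl]oxiran-2-yl}methyl)-1,3-dithian-2-yl]ethanol | COc1cc([C@@H](O)CC2(C[C@@H]3O[C@H]3Cc3ccc(OCc4ccccc4)cc3)SCCCS2)ccc1OCc1ccccc1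
A7 | alternative 3 | tris(tert-butyldimethylsilyl) ether of 17 (identical with 16) | COc1cc([C@@H]2CC(=O)C[C@H]([C@@H](O[Si](C)(C)C(C)(C)C)Cc3ccc(O[Si](C)(C)C(C)(C)C)cc3)O2)ccc1O[Si](C)(C)C(C)(C)C
A8 | alternative 3 | 2,6-cis-6-[4-(tert-butyldimethylsilyloxy)-3-methoxyphenyl]-2-{(1S)-1-(tert-butyldimethylsilyloxy)-2-[4-(tert-butyldimethylsilyloxy)phenyl]ethyl}-4-methylene-1,3-dioxane, (6S) | COc1cc([C@@H]2CC(=C)O[C@H]([C@@H](O[Si](C)(C)C(C)(C)C)Cc3ccc(O[Si](C)(C)C(C)(C)C)cc3)O2)ccc1O[Si](C)(C)C(C)(C)C
A9 | alternative 3 | (S)-3-[4-(tert-butyldimethylsilyloxy)-3-methoxyphenyl]-3-hydroxypropanoic acid | COc1cc([C@@H](O)CC(=O)O)ccc1O[Si](C)(C)C(C)(C)C
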